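The runs are calculated with made-up constants; the scatter is artificial.

I started with an easy step: in each row of the midnight run I added ring and starting material, the two things the analysis sees.

| flask | starting material | protic impurity | temperature | remark | time |
|---|---|---|---|---|---|
| midnight | 0.32 M | 0.064 M | 110 °C | run made earlier |  |
| elm | 0.64 M | 0.0640 M |  | at 110 °C until 1.0 min, from then on at 150 °C | 2.0 min |
| ash | 0.64 M | 0.0640 M | 110 °C |  | 2.0 min |
| larch | 0.64 M | 0.0640 M | 150 °C |  | 2.0 min |
| oak | 0.64 M | 0.0640 M | 130 °C |  | 2.0 min |

midnight run (percent of the starting material charged)

| time / s | ring / % | starting material / % |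
|---|---|---|
| 10.0 | 64.9 | 27.4 |
| 15.0 | 77.4 | 15.9 |
| 20.0 | 85.9 | 10.2 |
| 25.0 | 90.0 | 5.6 |
| 30.0 | 92.8 | 2.7 |
| 40.0 | 94.3 | 0.9 |

(each reading ± 0.5 percentage points)

- the analysis behind the earlier runs scatters by 0.5 percentage points, standard deviation
- a reading or a percentage of ring counts all its forms, free or not
- the earlier runs do not show what temperature does; that part of a forecast is a guess

- which flask leads in amount of ring, in percent of the starting material charged ("all alike" within 1.5 percentage points) (elm / ash / larch / oak / all alike)
- how much ring is there at the end, in percent of the starting material charged: elm
- how much ring is there at the end, in percent of the starting material charged: ash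
- how much ring is there at the end, in percent of the starting material charged: larch
- how much ring is there at the end, in percent of the starting material charged: oak

The first row sums to 92.3%, and the sum stands at 95.5% in the 30.0 s row, so part of the missing material came back. The last row sums to 95.2%, no different within the scatter of 0.5 percentage points on each reading. What stayed missing there I called the lost share, 4.80%, the part of the charge that reached neither ring nor starting material.

The charge in ash is twice that of the midnight run, at the same c(protic impurity). My zero of the scale was the equal-order case: if ring and loss are both first order in c(starting material), with the impurity step pseudo-first-order, c(starting material) cancels from their ratio and the lost share stays put. A loss second order in starting material would move it up to 9.60%. A loss of the same molar amount in both flasks would move it down to 2.40%. I took the zero, and since 2.0 min is longer than the 40.0 s of the last row, I put ash at 95.2% ring, with heat a guess for the other flasks.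

The forecast gave 95% for elm, 95.5% for ash, 94% for larch and 95% for oak, hence all alike, holding that “All flasks should therefore finish”.

The flasks gave 94.7% for elm, 94.7% for ash, 95.8% for larch and 95.4% for oak, so all alike.

    starting material + protic impurity → quenched substrate (k = 0.0550 /M/s, Ea = 64.0 kJ/mol)
    2 starting material ⇌ open dimer (K = 0.460 /M, k = 0.0973 /M/s, Ea = 78.0 kJ/mol, ΔH = −22.0 kJ/mol)
    starting material → ring (k = 0.124 /s, Ea = 90.0 kJ/mol)
    crystals ⇌ ring, rate k4*(cs4 - [ring]) while solid is left; crystals form when [ring] > cs4 (solubility = 0.410 M, k = 0.265 /s)
    starting material + ring → side product (k = 0.00663 /M/s, Ea = 88.0 kJ/mol)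
    (constants at 110 °C)

Ash lost 5.30% against my lost share of 4.80%, and at 2.00 min it held 2.39% quenched substrate and 2.89% side product. A further flask like elm, charged with 1.6 M of starting material, gave 93.5% ring, so it lost 6.50%, more than 4.80%, and its side product stood at 4.57%.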